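**Retrosynthetic overview**
1. Target 13 is an oxolane (O1, C2 aryl, C3 CH2OAc, C4 benzyl, C5 H2; 2,3-trans, 3,4-cis). It is taken back to diacetate 12 (one hydrogenolysis removes three benzyl ethers and the benzylic acetate), then to diol 11, then to lactol 8 plus aryl Grignard 10.
2. The benzylic CH2 on C4 is traced to a lactone carbonyl tied to the CH2O on C3: cis-fused bicyclic lactone 7, which locks the 3,4-cis relation.
3. Key disconnection of 7: O1–C5 of the oxolane is a CH2=O unit bonded to nothing but C2 and C4; C2 is benzylic to a para-oxygenated arene (donor) and C4 is α to the lactone carbonyl (acceptor). The oxolane is therefore the formal [3+2] adduct of formaldehyde and donor–acceptor cyclopropane 6, forming C4–C5 and O1–C2 together.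
4. 6 comes from enantioselective intramolecular cyclopropanation of Z-allylic diazoacetate 5, made from aldehyde 1 (Z-olefination, reduction, diazoacetylation).
5. Ring order: cyclopropane and γ-lactone together (step 4), oxolane at the expense of the cyclopropane (step 5), lactone opened (steps 6 and 7).

Key step: step 5

Assumption: Rh2(5R-MEPY)4 is taken to give the (1S,5R) lactone series from Z-allylic diazoacetates, by analogy with the sense of induction known for this catalyst family; if the sense proves opposite, the 5S catalyst is used and nothing else changes.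

**Step 1**
Reactants: 1 3,4-bis(benzyloxy)benzaldehyde
Product: 2 methyl (2Z)-3-[3,4-bis(benzyloxy)phenyl]prop-2-enoate
Conditions: (CF3CH2O)2P(O)CH2CO2Me, KN(SiMe3)2, 18-crown-6, THF, −78 °C
Reagents that add atoms: methyl bis(2,2,2-trifluoroethyl)phosphonoacetate, COC(=O)CP(=O)(OCC(F)(F)F)OCC(F)(F)F
Why: Still–Gennari variant of the Horner–Wadsworth–Emmons olefination; the electron-poor phosphonate under dissociating conditions eliminates faster than the adducts equilibrate, so the Z-enoate should dominate with an aryl aldehyde.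

**Step 2**
Reactants: 2 methyl (2Z)-3-[3,4-bis(benzyloxy)phenyl]prop-2-enoate
Product: 3 (2Z)-3-[3,4-bis(benzyloxy)phenyl]prop-2-en-1-ol
Conditions: i-Bu2AlH (2.2 equiv), CH2Cl2, −78 °C; aqueous potassium sodium tartrate work-up
Reagents that add atoms: none
Why: Low-temperature i-Bu2AlH reduction of an enoate is a 1,2-reduction that leaves the Z double bond and the benzyl ethers untouched.

**Step 3**
Reactants: 3 (2Z)-3-[3,4-bis(benzyloxy)phenyl]prop-2-en-1-ol
Product: 5 (2Z)-3-[3,4-bis(benzyloxy)phenyl]prop-2-en-1-yl 2-diazoacetate, via tosylhydrazone ester 4 (not isolated)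
Conditions: TsNHN=CHCOCl, PhNMe2, CH2Cl2, 0 °C; then Et3N, 0 °C to rt
Reagents that add atoms: glyoxylic acid chloride p-toluenesulfonylhydrazone, Cc1ccc(cc1)S(=O)(=O)NN=CC(Cl)=O
Why: House–Corey–Myers diazoacetate synthesis; O-acylation by the acid chloride is followed by triethylamine-induced loss of p-toluenesulfinate from the tosylhydrazone (Bamford–Stevens type), under conditions that should not isomerise the Z-alkene.

**Step 4**
Reactants: 5 (2Z)-3-[3,4-bis(benzyloxy)phenyl]prop-2-en-1-yl 2-diazoacetate
Product: 6 (1S,5R,6S)-6-[3,4-bis(benzyloxy)phenyl]-3-oxabicyclo[3.1.0]hexan-2-one (aryl endo, cis to the C4 methylene)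
Conditions: Rh2(5R-MEPY)4 {dirhodium tetrakis[methyl (5R)-2-oxopyrrolidine-5-carboxylate]} (1 mol %), CH2Cl2, reflux, slow addition of 5
Reagents that add atoms: none
Why: Doyle-type enantioselective intramolecular cyclopropanation by a chiral dirhodium carboxamidate carbenoid; addition to the Z-alkene is stereospecific (aryl ends endo), the catalyst selects the alkene face and so sets C1 and C5 (and with them C6), and Z-disubstituted allylic diazoacetates are a favourable substrate class for this catalyst.

**Step 5**
Reactants: 6 (1S,5R,6S)-6-[3,4-bis(benzyloxy)phenyl]-3-oxabicyclo[3.1.0]hexan-2-one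
Product: 7 (1R,5R,6S)-6-[3,4-bis(benzyloxy)phenyl]-3,7-dioxabicyclo[3.3.0]octan-2-one (cis-fused, aryl exo)
Conditions: paraformaldehyde (5 equiv CH2O), Sc(OTf)3 (20 mol %), 4 Å molecular sieves, ClCH2CH2Cl, rt to 50 °C
Reagents that add atoms: formaldehyde (from paraformaldehyde), C=O
Why: Proposed new method: Sc(OTf)3 bound to the lactone carbonyl should ionise the cyclopropane bond between C6 (benzylic, pushed by the para-benzyloxy group) and C1 (pulled by the carbonyl, and the only ring bond aligned with its π system) to a scandium lactone enolate/para-alkoxybenzyl cation pair, whose enolate carbon adds to formaldehyde (aldol, new C–C bond) and whose cationic carbon is then captured by the new oxygen (new C–O bond); an SN2-like attack of the formaldehyde oxygen on C6 followed by C–C closure would lead to the same product. The closest known reaction type is the Lewis-acid-catalysed formal [3+2] cycloaddition of 2-arylcyclopropane-1,1-diesters with aldehydes to oxolanes, which has served tetrahydrofuran lignan synthesis; new here are the single lactone acceptor held in a bicycle and formaldehyde as the two-atom partner. The oxolane is the only ring closed, by 5-exo-trig attack of oxygen on the benzylic cation (or, in the inverted order, by 5-(enolexo)-endo-trig C–C closure on the oxocarbenium ion). C1 is re-formed cis to C5 because a 3,7-dioxabicyclo[3.3.0]octanone can only be cis-fused, and C6 takes the aryl group exo (trans to the lactone CH2) both by inversion of the endo-aryl cyclopropane and by closure of the planar cation on its open face, while reversible Lewis-acid ionisation of the benzylic C–O bond should drain any endo isomer to the exo one, so the step is stereoconvergent at C6. The absolute configuration is carried by C5, whose bonds are never broken. The selectivity needed is cleavage of C1–C6 rather than C1–C5 or C5–C6, secured because donor and acceptor flank only that bond, and capture of the cation by oxygen rather than by the arene, favoured by the five-membered closure.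

**Step 6**
Reactants: 7 (1R,5R,6S)-6-[3,4-bis(benzyloxy)phenyl]-3,7-dioxabicyclo[3.3.0]octan-2-one
Product: 8 (1R,5R,6S)-6-[3,4-bis(benzyloxy)phenyl]-3,7-dioxabicyclo[3.3.0]octan-2-ol (both anomers at C2)
Conditions: i-Bu2AlH (1.1 equiv), CH2Cl2, −78 °C
Reagents that add atoms: none
Why: Partial reduction of a γ-lactone; the tetrahedral aluminium hemiacetal is stable at −78 °C and gives the lactol on work-up, with no stereocenter touched apart from the new, inconsequential anomeric one.

**Step 7**
Reactants: 8 (1R,5R,6S)-6-[3,4-bis(benzyloxy)phenyl]-3,7-dioxabicyclo[3.3.0]octan-2-ol; 9 1-(benzyloxy)-4-bromo-2-methoxybenzene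
Product: 11 [(2S,3R,4R)-2-[3,4-bis(benzyloxy)phenyl]-4-{[4-(benzyloxy)-3-methoxyphenyl](hydroxy)methyl}oxolan-3-yl]methanol (both carbinol epimers), via arylmagnesium bromide 10 (not isolated)
Conditions: 9, Mg, THF, reflux; then 8 (to 3 equiv of 10), THF, 0 °C to rt; aqueous NH4Cl
Reagents that add atoms: none
Why: Grignard addition to a lactol through its ring-opened hydroxy aldehyde (the first equivalent deprotonates, the next adds), as used to open samin-type lactols; the new carbinol center forms as a mixture that does not matter because its oxygen is removed in step 9.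

**Step 8**
Reactants: 11 [(2S,3R,4R)-2-[3,4-bis(benzyloxy)phenyl]-4-{[4-(benzyloxy)-3-methoxyphenyl](hydroxy)methyl}oxolan-3-yl]methanol
Product: 12 [(2S,3R,4R)-4-{(acetyloxy)[4-(benzyloxy)-3-methoxyphenyl]methyl}-2-[3,4-bis(benzyloxy)phenyl]oxolan-3-yl]methyl acetate (both epimers at the benzylic acetate carbon)
Conditions: Ac2O, pyridine, DMAP (cat.), CH2Cl2, rt
Reagents that add atoms: acetic anhydride, CC(=O)OC(C)=O
Why: DMAP-catalysed acetylation of a primary and a secondary benzylic alcohol; no selectivity is needed because the benzylic acetate is the leaving group of the next step and the primary acetate is the one kept in the target.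

**Step 9**
Reactants: 12 [(2S,3R,4R)-4-{(acetyloxy)[4-(benzyloxy)-3-methoxyphenyl]methyl}-2-[3,4-bis(benzyloxy)phenyl]oxolan-3-yl]methyl acetate
Product: 13 [(2S,3R,4R)-2-(3,4-dihydroxyphenyl)-4-[(4-hydroxy-3-methoxyphenyl)methyl]oxolan-3-yl]methyl acetate
Conditions: H2 (1 atm), 10% Pd/C, EtOAc, rt
Reagents that add atoms: none
Why: Heterogeneous hydrogenolysis should cleave the three aryl benzyl ethers and the benzylic C–OAc bond (an ester leaving group that, after debenzylation, sits on a para-hydroxybenzyl carbon and can also leave through a quinone methide that is hydrogenated at once), while the oxolane C2–O1 bond (a benzylic ether with an alkoxide leaving group), the primary acetate and the three stereocenters should persist under neutral conditions.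

**Compound list**
1 | 3,4-bis(benzyloxy)benzaldehyde | O=Cc1ccc(OCc2ccccc2)c(OCc2ccccc2)c1 | starting material
2 | methyl (2Z)-3-[3,4-bis(benzyloxy)phenyl]prop-2-enoate | COC(=O)/C=C\c1ccc(OCc2ccccc2)c(OCc2ccccc2)c1 | intermediate
3 | (2Z)-3-[3,4-bis(benzyloxy)phenyl]prop-2-en-1-ol | OC/C=C\c1ccc(OCc2ccccc2)c(OCc2ccccc2)c1 | intermediate
4 | (2Z)-3-[3,4-bis(benzyloxy)phenyl]prop-2-en-1-yl 2-[2-(4-methylbenzenesulfonyl)hydrazinylidene]acetate | Cc1ccc(cc1)S(=O)(=O)NN=CC(=O)OC/C=C\c1ccc(OCc2ccccc2)c(OCc2ccccc2)c1 | intermediate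
5 | (2Z)-3-[3,4-bis(benzyloxy)phenyl]prop-2-en-1-yl 2-diazoacetate | [N-]=[N+]=CC(=O)OC/C=C\c1ccc(OCc2ccccc2)c(OCc2ccccc2)c1 | intermediate
6 | (1S,5R,6S)-6-[3,4-bis(benzyloxy)phenyl]-3-oxabicyclo[3.1.0]hexan-2-one | O=C1OC[C@@H]2[C@H](c3ccc(OCc4ccccc4)c(OCc4ccccc4)c3)[C@H]12 | intermediate
7 | (1R,5R,6S)-6-[3,4-bis(benzyloxy)phenyl]-3,7-dioxabicyclo[3.3.0]octan-2-one | O=C1[C@H]2CO[C@H](c3ccc(OCc4ccccc4)c(OCc4ccccc4)c3)[C@H]2CO1 | intermediate
8 | (1R,5R,6S)-6-[3,4-bis(benzyloxy)phenyl]-3,7-dioxabicyclo[3.3.0]octan-2-ol (anomeric mixture) | OC1[C@H]2CO[C@H](c3ccc(OCc4ccccc4)c(OCc4ccccc4)c3)[C@H]2CO1 | intermediate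
9 | 1-(benzyloxy)-4-bromo-2-methoxybenzene | COc1cc(Br)ccc1OCc1ccccc1 | starting material
10 | [4-(benzyloxy)-3-methoxyphenyl]magnesium bromide | COc1cc([Mg]Br)ccc1OCc1ccccc1 | intermediate
11 | [(2S,3R,4R)-2-[3,4-bis(benzyloxy)phenyl]-4-{[4-(benzyloxy)-3-methoxyphenyl](hydroxy)methyl}oxolan-3-yl]methanol (carbinol epimers) | COc1cc(C(O)[C@H]2CO[C@H](c3ccc(OCc4ccccc4)c(OCc4ccccc4)c3)[C@H]2CO)ccc1OCc1ccccc1 | intermediate
12 | [(2S,3R,4R)-4-{(acetyloxy)[4-(benzyloxy)-3-methoxyphenyl]methyl}-2-[3,4-bis(benzyloxy)phenyl]oxolan-3-yl]methyl acetate | COc1cc(C(OC(C)=O)[C@H]2CO[C@H](c3ccc(OCc4ccccc4)c(OCc4ccccc4)c3)[C@H]2COC(C)=O)ccc1OCc1ccccc1 | intermediate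
13 | [(2S,3R,4R)-2-(3,4-dihydroxyphenyl)-4-[(4-hydroxy-3-methoxyphenyl)methyl]oxolan-3-yl]methyl acetate | COc1cc(C[C@H]2CO[C@H](c3ccc(O)c(O)c3)[C@H]2COC(C)=O)ccc1O | target

**Step count**
Total steps: 9. Longest linear sequence: 9 steps (1 to 13); bromide 9 enters in step 7.

**Steps most likely to fail**

Step 5 (proposed new method). With a single acceptor the cyclopropane may not ionise. If it does, the zwitterion may lose a proton to a ring-opened unsaturated lactone, or the benzylic cation or activated formaldehyde may be intercepted by the electron-rich arene before oxygen capture. The fallback brings the substrate into the established diacceptor class and sets out from 3. Acylation with methyl malonyl chloride (pyridine, CH2Cl2, 0 °C) should give (2Z)-3-[3,4-bis(benzyloxy)phenyl]prop-2-en-1-yl methyl propanedioate F1. Diazo transfer (p-acetamidobenzenesulfonyl azide, Et3N, MeCN) should give the diazomalonate F2. Intramolecular cyclopropanation (CuOTf with a tert-butyl bis(oxazoline) ligand, or Rh2(OAc)4 followed by resolution on a chiral stationary phase) should give the 1-methoxycarbonyl analogue of 6, methyl 6-endo-aryl-2-oxo-3-oxabicyclo[3.1.0]hexane-1-carboxylate F3. The known type of [3+2] cycloaddition with formaldehyde (paraformaldehyde, Sn(OTf)2, ClCH2CH2Cl) should give the 1-methoxycarbonyl analogue of 7, F4. Krapcho demethoxycarbonylation (LiCl, wet DMSO, 130 °C) then returns to 7, the cis ring fusion being forced on protonation. The price is weaker enantiocontrol in the cyclopropanation.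

Step 9. Hydrogenolysis may run on into the oxolane C2–O1 benzylic bond, or the quinone methide on the way may tautomerise to a styrene and erode C4. The fallback separates the two tasks and sets out from 12. Ionic deoxygenation (Et3SiH, BF3·OEt2, CH2Cl2, −78 to −30 °C) ionises only the benzylic acetate and should give [(2S,3R,4R)-4-{[4-(benzyloxy)-3-methoxyphenyl]methyl}-2-[3,4-bis(benzyloxy)phenyl]oxolan-3-yl]methyl acetate F5. A short neutral debenzylation (H2, Pd/C, EtOAc, stopped after three equivalents of hydrogen) then returns to 13.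

Step 7. The magnesium lactolate may open too slowly, or the basic Grignard reagent may enolise the open aldehyde and epimerise C4 of the future oxolane. The fallback adds the aryl group at the lactone stage and sets out from 7. 4-(Benzyloxy)-3-methoxyphenyllithium (from 9, n-BuLi, THF, −78 °C) should add once to give the hemiketal (1R,5R,6S)-2-[4-(benzyloxy)-3-methoxyphenyl]-6-[3,4-bis(benzyloxy)phenyl]-3,7-dioxabicyclo[3.3.0]octan-2-ol F6. NaBH4 (MeOH/THF, 0 °C) should reduce its open hydroxy-ketone form and so return to 11.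

**Further compounds**
F1 | step 5 | (2Z)-3-[3,4-bis(benzyloxy)phenyl]prop-2-en-1-yl methyl propanedioate | COC(=O)CC(=O)OC/C=C\c1ccc(OCc2ccccc2)c(OCc2ccccc2)c1
F2 | step 5 | (2Z)-3-[3,4-bis(benzyloxy)phenyl]prop-2-en-1-yl methyl 2-diazopropanedioate | COC(=O)C(=[N+]=[N-])C(=O)OC/C=C\c1ccc(OCc2ccccc2)c(OCc2ccccc2)c1
F3 | step 5 | methyl 6-endo-[3,4-bis(benzyloxy)phenyl]-2-oxo-3-oxabicyclo[3.1.0]hexane-1-carboxylate (configuration at C5 and C6 as in 6) | O=C1OC[C@@H]2[C@H](c3ccc(OCc4ccccc4)c(OCc4ccccc4)c3)[C@]12C(=O)OC
F4 | step 5 | methyl 6-exo-[3,4-bis(benzyloxy)phenyl]-2-oxo-3,7-dioxabicyclo[3.3.0]octane-1-carboxylate (configuration at C5 and C6 as in 7) | O=C1[C@@]2(C(=O)OC)CO[C@H](c3ccc(OCc4ccccc4)c(OCc4ccccc4)c3)[C@H]2CO1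
F5 | step 9 | [(2S,3R,4R)-4-{[4-(benzyloxy)-3-methoxyphenyl]methyl}-2-[3,4-bis(benzyloxy)phenyl]oxolan-3-yl]methyl acetate | COc1cc(C[C@H]2CO[C@H](c3ccc(OCc4ccccc4)c(OCc4ccccc4)c3)[C@H]2COC(C)=O)ccc1OCc1ccccc1
F6 | step 7 | (1R,5R,6S)-2-[4-(benzyloxy)-3-methoxyphenyl]-6-[3,4-bis(benzyloxy)phenyl]-3,7-dioxabicyclo[3.3.0]octan-2-ol | OC1(c3ccc(OCc4ccccc4)c(OC)c3)[C@H]2CO[C@H](c3ccc(OCc4ccccc4)c(OCc4ccccc4)c3)[C@H]2CO1
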